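**The problem**

Target 14, (3-chloro-2-hydroxy-4,6-dimethoxyphenyl)(4-hydroxy-2-methoxy-6-methylphenyl)methanone, is a benzophenone in which one carbonyl carbon joins ring A (C1 ketone, C2 OH, C3 Cl, C4 and C6 OMe) to ring B (C1' ketone, C2' CH3, C4' OH, C6' OMe). All four positions ortho to the ketone are substituted, so a late union of two finished rings at that carbon would be the hardest bond to make. There is no stereocenter, and the aryl–carbonyl bonds should rotate too fast for isolable atropisomers, so the task is purely regiochemical. Five oxygens must end as three methyl ethers (O4, O6, O6') and two free phenols (O2, O4'), and the one chlorine must go to C3, not to C5 or ring B. The fragile features are the C3–Cl bond (reductive loss), the methyl ethers ortho to the ketone (Lewis-acid cleavage) and the electron-rich rings, which over-halogenate easily and oxidize in base at the polyphenol stage. One helpful feature is that the O2 phenol is hydrogen-bonded to the ketone, which sets it apart from every other oxygen. The other is that ring A, with the acyl group at C1 and oxygens at C2, C4 and C6, is an acylphloroglucinol, the Claisen-folded form of a 7-aryl-3,5,7-trioxoheptanoate: chain carbons C6, C1, C2, C3, C4, C5 become ring A C1 to C6, and the ring is symmetric until chlorine and methyl groups are added.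

**Retrosynthesis**

14 from 13. The last bond cut is the benzylic C–O bond on O4'. The ring B phenol must be masked, because otherwise it could not be told apart from the ring A oxygens during methylation. A benzyl ether is chosen because it survives hot hydroxide, acid chloride formation, a lithium dianion, boiling methanolic Mg(OMe)2, dimethyl sulfate and a chlorinating agent. Silyl or acyl groups would not survive, and a fourth methyl ether could not be removed selectively. The forward step must cleave the benzyl ether without touching C3–Cl.

13 from 12. The C3–Cl bond is cut. Chlorinating after methylation is preferred to chlorinating before it, because in 12 the only free phenol of ring A is the chelated O2–H, and C3 is the position ortho to it. With chlorine put in earlier, the two ortho oxygens would have to be told apart by methylation alone. The forward step needs one chlorine, at C3, on ring A.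

12 from 11. The O4–CH3 and O6–CH3 bonds are cut. Ring A of 11 is a symmetric 2,4,6-trihydroxyaryl ketone. Its two ortho hydroxyls are equivalent, and whichever one stays hydrogen-bonded to the ketone resists alkylation, so a twofold methylation can give only 12. The precursor has no differentiated ring A oxygens at all, a real simplification.

11 from 9 (through 10). The ring A C1–C2 bond is cut, which unfolds ring A into the open-chain triketo ester 10; 10 is stored as its lactone, the 4-hydroxy-2-pyranone 9. The neighbouring cut, at the ketone–ring A bond, would mean Friedel–Crafts acylation of a phloroglucinol by the hindered ring B acid, which forms the tetra-ortho-substituted ketone between two finished rings. In 9 that ketone already exists and ring A grows around it. The precursor has one carbocycle fewer and is a stable solid. The forward reaction must open the lactone and close the chain by Claisen rather than aldol condensation.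

9 from 6 and 7 (through 8). The bond between the ring B ketone carbon and the adjacent CH2 is cut. This gives acid chloride 6 and the dianion 8 of commercial pyranone 7, whose 6-methyl carbanion is its most nucleophilic site. The forward step is a C-acylation at a hindered carbonyl, so the most reactive acyl donor is used and the dianion is taken in excess.

6 back to 1 and 2. Acid chloride 6 comes from acid 5, and 5 from ester 4 by saponification. Ester 4 comes from 3 by methylation of the chelated 2-OH, and 3 from methyl orsellinate 1 and benzyl bromide 2 by benzylation of the unchelated 4-OH. Ring B is bought complete; only the order of the two O-alkylations matters, and the hydrogen bond of the 2-OH to the ester fixes it.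

**Roads not taken**

Alternative 1: Ring B would be built last by a Diels–Alder reaction, cutting C1'–C6' and C2'–C3'. The partners are the ring A ynone 1-(2-benzyloxy-3-chloro-4,6-dimethoxyphenyl)but-2-yn-1-one A2 and the diene 1,1-dimethoxy-3-(trimethylsilyloxy)buta-1,3-diene A3. The unsubstituted terminus of A3 should bond to the methyl-bearing alkyne carbon of A2 and the ketene acetal carbon to the carbon next to the ketone. Loss of one methoxy group and of the silyl group on acidic work-up would then give (2-benzyloxy-3-chloro-4,6-dimethoxyphenyl)(4-hydroxy-2-methoxy-6-methylphenyl)methanone A1 as the product of the key step. A1 would be one debenzylation from 14.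
- Merits: the route is convergent, diene polarization fixes the ring B pattern, the 4'-OH emerges free, and chlorine is in place before the rings are joined. In that last respect it is better than the chosen plan, which has to win a late site-selective chlorination.
- Weak points: A2 needs a pentasubstituted ring A building block with chlorine, a protected phenol and a carbonyl in defined positions, so the regiochemical question is only moved to an earlier ring A substitution. A3 is moisture-sensitive. The dienophile is a disubstituted alkyne with a twisted, hindered aroyl group, where conjugate addition without ring closure can compete.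
- Comparison: the length is comparable. The chosen plan offers cheap ring B and pyranone starting materials, a symmetric ring A at the ring-forming step, and a chelated phenol to direct the chlorine.

Alternative 2: An aryne would be inserted into the C–C bond of a ring A β-keto ester, cutting C1'–C(=O) and C2'–CH2. The partners are methyl 3-(2-benzyloxy-3-chloro-4,6-dimethoxyphenyl)-3-oxopropanoate A5 and 5-(benzyloxy)-3-methoxy-2-(trimethylsilyl)phenyl trifluoromethanesulfonate A6. Fluoride would release the aryne from A6 and the enolate of A5 would add at the aryne carbon remote from methoxy. The aryl anion next to methoxy would then attack the ketone, and the four-membered alkoxide would fragment to methyl 2-[5-benzyloxy-2-(2-benzyloxy-3-chloro-4,6-dimethoxybenzoyl)-3-methoxyphenyl]acetate A4 as the product of the key step.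
- Merits: two C–C bonds form in one convergent step, the methoxy group gives reliable aryne regiochemistry, and chlorine is preinstalled.
- Weak points: A4 carries CH2CO2Me where 14 has CH3, so a carbon must be excised by saponification and decarboxylation of an arylacetic acid. A6 takes several steps to prepare. The aryl anion must add to a ketone already flanked by two ortho substituents. Two benzyl ethers must be removed next to the aryl chloride.
- Comparison: it is more convergent, but longer overall and ends with the same dechlorination risk doubled. The chosen plan builds the hindered ketone early, from an acid chloride and a primary carbanion.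

Alternative 3: Ring B would come from an inverse-demand Diels–Alder reaction, cutting C2'–C3' and C4'–C5'. The partners are 5-(2-benzyloxy-3-chloro-4,6-dimethoxybenzoyl)-4-methoxy-6-methyl-2H-pyran-2-one A8 and 1,1-bis(benzyloxy)ethene A9. The bridged lactone would aromatize by decarboxylation and loss of one benzyloxy group to give (2-benzyloxy-3-chloro-4,6-dimethoxyphenyl)(4-benzyloxy-2-methoxy-6-methylphenyl)methanone A7 as the product of the key step. A7 would need only the removal of both benzyl ethers to reach 14.
- Merits: every substituent of 14 is delivered in one step, with both phenols under the same protecting group. The endgame is a single deprotection, shorter than the three steps the chosen plan needs after its key step.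
- Weak points: A8 is hard to reach, because electrophiles attack 4-oxygenated 2-pyranones at C3, not C5, so the 5-aroyl isomer needs a de novo pyranone synthesis on the hindered ring A ketone. The 4-methoxy group lowers the diene's electron demand, so heat would be needed. A9 is not a stock reagent and hydrolyses readily. Two benzyl ethers must come off beside the chloride.
- Comparison: the chosen plan has a longer endgame, but every intermediate comes from stock materials by standard reactions.

Key step: step 6

Remark on the chemistry: 14 has no stereogenic element; 8 is drawn as its dilithium salt and 10 as the neutral triketo ester, although 10 exists in the flask as a magnesium polyenolate.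

**Route**

Step 1
Reactants: 1 methyl 2,4-dihydroxy-6-methylbenzoate; 2 benzyl bromide
Product: 3 methyl 4-(benzyloxy)-2-hydroxy-6-methylbenzoate
Conditions: 2 (1.05 equiv), K2CO3 (1.2 equiv), acetone, reflux
Reagents that add atoms: none
Why: Williamson etherification; the 2-OH is hydrogen-bonded to the ester carbonyl and much less nucleophilic, so the 4-OH is benzylated selectively, as is usual for orsellinate esters.

Step 2
Reactants: 3 methyl 4-(benzyloxy)-2-hydroxy-6-methylbenzoate
Product: 4 methyl 4-(benzyloxy)-2-methoxy-6-methylbenzoate
Conditions: MeI (3 equiv), K2CO3 (3 equiv), DMF, 50 °C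
Reagents that add atoms: iodomethane, CI
Why: Williamson O-methylation of the remaining chelated phenol, which yields to excess iodomethane in a dipolar aprotic solvent; no other acidic site is present.

Step 3
Reactants: 4 methyl 4-(benzyloxy)-2-methoxy-6-methylbenzoate
Product: 5 4-(benzyloxy)-2-methoxy-6-methylbenzoic acid
Conditions: KOH (10 equiv), DMSO–H2O 4:1, 90 °C; then 1 M HCl, 0 °C
Reagents that add atoms: potassium hydroxide, [K+].[OH-]
Why: Saponification of a di-ortho-substituted benzoate, which needs poorly solvated hydroxide in wet DMSO; both aryl ethers are inert to base, and cold acidification avoids protodecarboxylation of the electron-rich acid.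

Step 4
Reactants: 5 4-(benzyloxy)-2-methoxy-6-methylbenzoic acid
Product: 6 4-(benzyloxy)-2-methoxy-6-methylbenzoyl chloride
Conditions: (COCl)2 (1.5 equiv), cat. DMF, CH2Cl2, 0 °C to rt; evaporate, use crude
Reagents that add atoms: oxalyl chloride, O=C(Cl)C(Cl)=O
Why: Acid chloride formation through the DMF-derived chloroiminium catalyst; these mild, Lewis-acid-free conditions leave the benzyl and methyl ethers intact.

Step 5
Reactants: 6 4-(benzyloxy)-2-methoxy-6-methylbenzoyl chloride; 7 4-hydroxy-6-methyl-2H-pyran-2-one
Product: 9 6-[2-(4-benzyloxy-2-methoxy-6-methylphenyl)-2-oxoethyl]-4-hydroxy-2H-pyran-2-one, via pyranone dianion dilithium salt 8 (not isolated)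
Conditions: 7 (2.2 equiv), LiN(iPr)2 (4.4 equiv), THF, −78 to 0 °C; then 6 (1 equiv), −78 °C to rt; 1 M HCl
Reagents that add atoms: none
Why: Crossed Claisen-type C-acylation of the pyranone dianion, whose last-formed 6-CH2 carbanion is its most nucleophilic site. The excess dianion deprotonates the more acidic product as it forms and so prevents a second acylation.

Step 6
Reactants: 9 6-[2-(4-benzyloxy-2-methoxy-6-methylphenyl)-2-oxoethyl]-4-hydroxy-2H-pyran-2-one
Product: 11 (4-benzyloxy-2-methoxy-6-methylphenyl)(2,4,6-trihydroxyphenyl)methanone, via open-chain triketo methyl ester 10 (not isolated)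
Conditions: Mg(OMe)2 (8 equiv), MeOH, reflux, Ar; then 1 M HCl, 0 °C
Reagents that add atoms: none
Why: Methoxide adds to the lactone carbonyl of 9 and opens the ring to the methyl 7-aryl-3,5,7-trioxoheptanoate 10, held as a magnesium polyenolate. The carbon between the C5 and C7 carbonyls (C6) then attacks the ester carbon C1 in an intramolecular Claisen condensation, a 6-(enolendo)-exo-trig closure that forms the ring A C1–C2 bond and closes ring A. Loss of methoxide and enolization give the aromatic triol, and formation of its phenoxide makes the sequence irreversible, whereas re-lactonization to 9 is reversible. The closest known reaction type is the base-induced opening of 6-(2-oxoalkyl)-4-hydroxy-2-pyranones and the Claisen cyclization of 3,5,7-triketo esters to acylphloroglucinols. No stereocenter is formed. The selectivity needed is Claisen over aldol closure, the latter being attack of C2 on the C7 ketone to give a biaryl resorcylate. It is secured because the C7 carbonyl is shielded and twisted by the ortho methyl and methoxy groups of ring B, because magnesium keeps the ketones enolized while activating the chelated ester, and because alkoxide rather than hydroxide keeps the terminus an ester and not a carboxylate. Ring A of 11 is symmetric, so the closure poses no regiochemical question.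

Step 7
Reactants: 11 (4-benzyloxy-2-methoxy-6-methylphenyl)(2,4,6-trihydroxyphenyl)methanone
Product: 12 (4-benzyloxy-2-methoxy-6-methylphenyl)(2-hydroxy-4,6-dimethoxyphenyl)methanone
Conditions: Me2SO4 (2.1 equiv), K2CO3 (2.5 equiv), acetone, reflux, Ar
Reagents that add atoms: dimethyl sulfate, COS(=O)(=O)OC
Why: Chelation-controlled Williamson methylation: the para hydroxyl and one of the two equivalent ortho hydroxyls react, and the remaining ortho phenol is held in a hydrogen bond to the ketone and resists weak base and two equivalents of reagent. This is the standard behaviour of 2,4,6-trihydroxyaryl ketones.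

Step 8
Reactants: 12 (4-benzyloxy-2-methoxy-6-methylphenyl)(2-hydroxy-4,6-dimethoxyphenyl)methanone
Product: 13 (4-benzyloxy-2-methoxy-6-methylphenyl)(3-chloro-2-hydroxy-4,6-dimethoxyphenyl)methanone
Conditions: NCS (1.05 equiv), MeCN, 0 °C to rt
Reagents that add atoms: N-chlorosuccinimide, O=C1CCC(=O)N1Cl
Why: Electrophilic aromatic chlorination. Ring A, a phloroglucinol monophenol, is the most nucleophilic ring, and halogenation of 2-hydroxy-4,6-dialkoxyaryl ketones goes to C3, ortho to the chelated phenol, rather than to the more crowded C5 between two methoxy groups. One equivalent of a mild reagent limits dichlorination.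

Step 9
Reactants: 13 (4-benzyloxy-2-methoxy-6-methylphenyl)(3-chloro-2-hydroxy-4,6-dimethoxyphenyl)methanone
Product: 14 (3-chloro-2-hydroxy-4,6-dimethoxyphenyl)(4-hydroxy-2-methoxy-6-methylphenyl)methanone
Conditions: H2 (1 atm), 10% Pd/C, EtOAc, rt; stop at full conversion of 13
Reagents that add atoms: none
Why: Catalytic hydrogenolysis of the benzyl aryl ether. In a neutral, base-free medium the hindered, electron-rich aryl chloride is cleaved much more slowly than the benzylic C–O bond, and the tetra-ortho-substituted chelated ketone is not reduced.

**Compound list**

1 | methyl 2,4-dihydroxy-6-methylbenzoate | COC(=O)c1c(C)cc(O)cc1O | starting material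
2 | benzyl bromide | BrCc1ccccc1 | starting material
3 | methyl 4-(benzyloxy)-2-hydroxy-6-methylbenzoate | COC(=O)c1c(C)cc(OCc2ccccc2)cc1O | intermediate
4 | methyl 4-(benzyloxy)-2-methoxy-6-methylbenzoate | COC(=O)c1c(C)cc(OCc2ccccc2)cc1OC | intermediate
5 | 4-(benzyloxy)-2-methoxy-6-methylbenzoic acid | OC(=O)c1c(C)cc(OCc2ccccc2)cc1OC | intermediate
6 | 4-(benzyloxy)-2-methoxy-6-methylbenzoyl chloride | ClC(=O)c1c(C)cc(OCc2ccccc2)cc1OC | intermediate
7 | 4-hydroxy-6-methyl-2H-pyran-2-one | Cc1cc(O)cc(=O)o1 | starting material
8 | dilithium dianion of 4-hydroxy-6-methyl-2H-pyran-2-one (O4 oxide, 6-CH2 carbanion) | [Li+].[Li+].[CH2-]c1cc([O-])cc(=O)o1 | intermediate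
9 | 6-[2-(4-benzyloxy-2-methoxy-6-methylphenyl)-2-oxoethyl]-4-hydroxy-2H-pyran-2-one | O=C(Cc1cc(O)cc(=O)o1)c1c(C)cc(OCc2ccccc2)cc1OC | intermediate
10 | methyl 7-(4-benzyloxy-2-methoxy-6-methylphenyl)-3,5,7-trioxoheptanoate (present as magnesium polyenolate) | COC(=O)CC(=O)CC(=O)CC(=O)c1c(C)cc(OCc2ccccc2)cc1OC | intermediate
11 | (4-benzyloxy-2-methoxy-6-methylphenyl)(2,4,6-trihydroxyphenyl)methanone | O=C(c1c(O)cc(O)cc1O)c1c(C)cc(OCc2ccccc2)cc1OC | intermediate
12 | (4-benzyloxy-2-methoxy-6-methylphenyl)(2-hydroxy-4,6-dimethoxyphenyl)methanone | COc1cc(O)c(C(=O)c2c(C)cc(OCc3ccccc3)cc2OC)c(OC)c1 | intermediate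
13 | (4-benzyloxy-2-methoxy-6-methylphenyl)(3-chloro-2-hydroxy-4,6-dimethoxyphenyl)methanone | COc1cc(OC)c(C(=O)c2c(C)cc(OCc3ccccc3)cc2OC)c(O)c1Cl | intermediate
14 | (3-chloro-2-hydroxy-4,6-dimethoxyphenyl)(4-hydroxy-2-methoxy-6-methylphenyl)methanone | COc1cc(OC)c(C(=O)c2c(C)cc(O)cc2OC)c(O)c1Cl | target

**Step count and risks**

Total step count: 9. Longest linear sequence: 9 steps, from 1 to 14; 2 and 7 are bought and enter at steps 1 and 5.

Least certain steps:

1. Key step (step 6). The likely failures are that lactone opening and Claisen closure do not outrun re-lactonization to 9, that aldol closure of C2 onto C7 competes, or that prolonged heating with alkoxide causes retro-Claisen loss of the aroyl group. All three stem from the low electrophilicity of the polyanionic chain. The fallback buys ring A instead of building it. Acid chloride 6 is esterified with commercial 3,5-dimethoxyphenol (Et3N, DMAP, CH2Cl2) to 3,5-dimethoxyphenyl 4-(benzyloxy)-2-methoxy-6-methylbenzoate F1. A Lewis-acid Fries rearrangement of F1 (TiCl4, CH2Cl2, 0 °C to rt) then moves the aroyl group to the position ortho to the phenol, held there by chelation to titanium. The fallback sets out from 6 and returns to the route at 12, bypassing 9 and 11.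

2. Acylation (step 5). Attack at the di-ortho-substituted carbonyl may be slow enough for O-acylation at O4 of the dianion, or for a second acylation of the product enolate, to compete. The fallback replaces the acyl donor by an aldehyde, which is less hindered and cannot over-react. Ester 4 is reduced (LiAlH4, THF) to [4-(benzyloxy)-2-methoxy-6-methylphenyl]methanol F2, and F2 is then oxidized (MnO2, CH2Cl2) to 4-(benzyloxy)-2-methoxy-6-methylbenzaldehyde F3. Dianion 8 adds to F3 to give racemic 6-[2-(4-benzyloxy-2-methoxy-6-methylphenyl)-2-hydroxyethyl]-4-hydroxy-2H-pyran-2-one F4, and F4 is oxidized with Dess–Martin periodinane (CH2Cl2, rt) to the ketone. The fallback sets out from 4 (and 7) and returns at 9.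

3. Chlorination (step 8). Site selectivity may be poor: attack at C5, attack on the dialkoxytoluene-like ring B, or a second chlorination, because both rings are electron-rich and ring A is partly deactivated by conjugation with the ketone. The fallback changes the order of events. Triol 11, whose ring A is symmetric and far more nucleophilic than ring B, is monochlorinated (NCS, 1 equiv, MeCN, 0 °C) to (4-benzyloxy-2-methoxy-6-methylphenyl)(3-chloro-2,4,6-trihydroxyphenyl)methanone F5. Twofold methylation of F5 as in step 7 then alkylates O4 and the unhindered O6, while the more acidic, chlorine-flanked O2 keeps the hydrogen bond to the ketone. This methylation selectivity is the less secure point of the fallback. It sets out from 11 and returns at 13.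

4. Debenzylation (step 9). Hydrodechlorination at C3 may accompany or follow benzyl cleavage if the catalyst is too active or the reaction runs on. The fallback uses a non-reductive Lewis-acid dealkylation: BCl3 with pentamethylbenzene as cation scavenger in CH2Cl2 at −78 °C. At that temperature the benzyl ether cleaves faster than the methyl ethers ortho to the ketone, and the ketone is tied up in the boron chelate of O2. The fallback sets out from 13 and returns at 14; it makes no new compound, so its entry F0 is empty.

**Further compounds**

F1 | step 6 | 3,5-dimethoxyphenyl 4-(benzyloxy)-2-methoxy-6-methylbenzoate | COc1cc(OC)cc(OC(=O)c2c(C)cc(OCc3ccccc3)cc2OC)c1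
F2 | step 5 | [4-(benzyloxy)-2-methoxy-6-methylphenyl]methanol | OCc1c(C)cc(OCc2ccccc2)cc1OC
F3 | step 5 | 4-(benzyloxy)-2-methoxy-6-methylbenzaldehyde | O=Cc1c(C)cc(OCc2ccccc2)cc1OC
F4 | step 5 | racemic 6-[2-(4-benzyloxy-2-methoxy-6-methylphenyl)-2-hydroxyethyl]-4-hydroxy-2H-pyran-2-one | OC(Cc1cc(O)cc(=O)o1)c1c(C)cc(OCc2ccccc2)cc1OC
F5 | step 8 | (4-benzyloxy-2-methoxy-6-methylphenyl)(3-chloro-2,4,6-trihydroxyphenyl)methanone | O=C(c1c(O)cc(O)c(Cl)c1O)c1c(C)cc(OCc2ccccc2)cc1OC
F0 | step 9 | none | none
A1 | alternative 1 | (2-benzyloxy-3-chloro-4,6-dimethoxyphenyl)(4-hydroxy-2-methoxy-6-methylphenyl)methanone | COc1cc(OC)c(C(=O)c2c(C)cc(O)cc2OC)c(OCc2ccccc2)c1Cl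
A2 | alternative 1 | 1-(2-benzyloxy-3-chloro-4,6-dimethoxyphenyl)but-2-yn-1-one | CC#CC(=O)c1c(OC)cc(OC)c(Cl)c1OCc1ccccc1
A3 | alternative 1 | 1,1-dimethoxy-3-(trimethylsilyloxy)buta-1,3-diene | COC(OC)=CC(=C)O[Si](C)(C)C
A4 | alternative 2 | methyl 2-[5-benzyloxy-2-(2-benzyloxy-3-chloro-4,6-dimethoxybenzoyl)-3-methoxyphenyl]acetate | COC(=O)Cc1cc(OCc2ccccc2)cc(OC)c1C(=O)c1c(OC)cc(OC)c(Cl)c1OCc1ccccc1
A5 | alternative 2 | methyl 3-(2-benzyloxy-3-chloro-4,6-dimethoxyphenyl)-3-oxopropanoate | COC(=O)CC(=O)c1c(OC)cc(OC)c(Cl)c1OCc1ccccc1
A6 | alternative 2 | 5-(benzyloxy)-3-methoxy-2-(trimethylsilyl)phenyl trifluoromethanesulfonate | COc1cc(OCc2ccccc2)cc(OS(=O)(=O)C(F)(F)F)c1[Si](C)(C)C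
A7 | alternative 3 | (2-benzyloxy-3-chloro-4,6-dimethoxyphenyl)(4-benzyloxy-2-methoxy-6-methylphenyl)methanone | COc1cc(OC)c(C(=O)c2c(C)cc(OCc3ccccc3)cc2OC)c(OCc2ccccc2)c1Cl
A8 | alternative 3 | 5-(2-benzyloxy-3-chloro-4,6-dimethoxybenzoyl)-4-methoxy-6-methyl-2H-pyran-2-one | COc1cc(=O)oc(C)c1C(=O)c1c(OC)cc(OC)c(Cl)c1OCc1ccccc1
A9 | alternative 3 | 1,1-bis(benzyloxy)ethene | C=C(OCc1ccccc1)OCc1ccccc1
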